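**Assumptions (one line each):** atraric acid (methyl 2,4-dihydroxy-3,6-dimethylbenzoate) is taken as a commercial building block. An (R)-selective azaphilone-forming flavin monooxygenase is available as a recombinant enzyme, and the keto-aldehyde and its isochromenol lactol interconvert at pH 7.5.

## Retrosynthesis
1. Mitorubrinic acid ← acylation of the tertiary C7-OH of an azaphilone with a protected orsellinoyl chloride, then one acidolysis that removes the tBu ester and two MOM groups.
2. The C7-hydroxy azaphilone, with its quaternary stereocentre, pyran ring and dearomatised carbocycle, ← flavin-monooxygenase hydroxylative dearomatisation and pyran closure of a 2,4-dihydroxy-3-methylbenzaldehyde keto-aldehyde (present as its isochromenol lactol).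
3. The lactol ← DIBAL partial reduction of a 3-(tBu acrylate) isocoumarin ← Wittig on a 3-formylisocoumarin ← acid cascade of the lateral-lithiation/acylation product of MOM-protected atraric acid with a glyoxal Weinreb amide.
4. Ring order: benzene (commercial), then isocoumarin lactone, then ring-opened keto-aldehyde/lactol, then pyran plus quaternary C7 (enzyme), then ester.

## Forward route

**Step 1**
Reactants: 1 methyl 2,2-dimethoxyacetate
Product: 2 2,2-dimethoxy-N-methoxy-N-methylacetamide
Conditions: MeNH(OMe)·HCl, i-PrMgCl (3 equiv), THF, –20 → 0 °C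
Reagents that add atoms: N,O-dimethylhydroxylamine hydrochloride, CNOC.Cl
Why: Weinreb amidation gives an acyl donor whose chelated tetrahedral adduct survives until quench, so the next step stops cleanly at the ketone; no stereocentre is formed.

**Step 2**
Reactants: 3 atraric acid (methyl 2,4-dihydroxy-3,6-dimethylbenzoate)
Product: 4 methyl 2,4-bis(methoxymethoxy)-3,6-dimethylbenzoate
Conditions: NaH (2.5 equiv), MOMCl (2.6 equiv), THF/DMF 4:1, 0 → 25 °C
Reagents that add atoms: chloromethyl methyl ether, ClCOC
Why: Phenoxide O-alkylation masks both phenols so that the lateral lithiation in the next step is not quenched; no stereocentre is formed.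

**Step 3**
Reactants: 4; 2
Product: 5 methyl 2-(3,3-dimethoxy-2-oxopropyl)-4,6-bis(methoxymethoxy)-5-methylbenzoate
Conditions: LDA (1.3 equiv), THF, –78 °C, 45 min; then 2 (1.5 equiv), –78 → 0 °C; aq. NH4Cl
Reagents that add atoms: none
Why: Ester-directed lateral lithiation (Harris-type) of the 6-methyl group followed by Weinreb acylation installs the masked glyoxal ketone chain; no stereocentre is formed.

**Step 4**
Reactants: 5
Product: 6 6,8-dihydroxy-7-methyl-1-oxo-1H-isochromene-3-carbaldehyde (isolated as its hydrate)
Conditions: 6 M aq. HCl/1,4-dioxane 1:2, 70 °C, 8 h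
Reagents that add atoms: water, O (supplies the aldehyde oxygen)
Why: One acid cascade cleaves both aryl MOM ethers, closes the enol-lactone (6-exo enol O-acylation with loss of MeOH) and hydrolyses the dimethyl acetal to the aldehyde; no stereocentre is formed.

**Step 5**
Reactants: 6; 7 tert-butyl (triphenylphosphoranylidene)acetate
Product: 8 tert-butyl (E)-3-(6,8-dihydroxy-7-methyl-1-oxo-1H-isochromen-3-yl)acrylate
Conditions: 7 (1.2 equiv), THF, 25 → 50 °C, 6 h
Reagents that add atoms: none (the ylide is reactant 7)
Why: Wittig olefination with a stabilised ylide is E-selective and tolerates free phenols, installing the acrylate carbon skeleton as a tBu ester.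

**Step 6**
Reactants: 8
Product: 9 tert-butyl (E)-3-(1,6,8-trihydroxy-7-methyl-1H-isochromen-3-yl)acrylate, the lactol. It is in equilibrium with the open keto-aldehyde tert-butyl (E)-5-(2-formyl-3,5-dihydroxy-4-methylphenyl)-4-oxopent-2-enoate.
Conditions: DIBAL-H (3.5 equiv), CH2Cl2, –78 °C, 1 h; MeOH quench; Rochelle salt, pH 6–7 work-up; used at once
Reagents that add atoms: none (hydride only)
Why: Two equivalents of DIBAL are consumed by the phenols, and the third reduces the lactone to the stable aluminium lactol at –78 °C, leaving the hindered tBu enoate untouched; the lactol opens to the salicylaldehyde/ketone in buffer, and no stereocentre is formed.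

**Step 7 (enzymatic key step)**
Reactants: 9
Product: 10 tert-butyl (E)-3-[(7R)-7-hydroxy-7-methyl-6,8-dioxo-7,8-dihydro-6H-isochromen-3-yl]acrylate
Conditions: (R)-selective azaphilone-forming FAD-dependent monooxygenase (AzaH/PigN-type, recombinant, 10 µM), FAD (20 µM), NADPH (0.2 mM) recycled with GDH/D-glucose, O2 (air), 50 mM KPi pH 7.5/DMSO 95:5, 1 mM substrate, 25 °C, 4 h; EtOAc extraction at pH 5. No thiols or amine buffers.
Reagents that add atoms: molecular oxygen, O=O (one O atom becomes the C7–OH)
Why: The flavin C4a-hydroperoxide hydroxylates C-3 of the bis-phenolate (the methyl-bearing carbon) with the active site fixing the enantioface, which sets the C7 quaternary stereocentre as R; the dienone then enolises and the ketone enol closes onto the aldehyde with loss of water to form the pyran ring (hydroxylative dearomatisation with pyran closure).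

**Step 8**
Reactants: 11 orcinaldehyde (2,4-dihydroxy-6-methylbenzaldehyde)
Product: 12 2,4-bis(methoxymethoxy)-6-methylbenzaldehyde
Conditions: NaH (2.4 equiv), MOMCl (2.5 equiv), THF, 0 → 25 °C
Reagents that add atoms: chloromethyl methyl ether, ClCOC
Why: Phenoxide alkylation masks the phenols as acid-labile MOM ethers that will be removed together with the tBu ester at the end; no stereocentre is formed.

**Step 9**
Reactants: 12
Product: 13 2,4-bis(methoxymethoxy)-6-methylbenzoic acid
Conditions: NaClO2 (3 equiv), NaH2PO4 (3 equiv), 2-methyl-2-butene (10 equiv), t-BuOH/H2O 3:1, 25 °C, 3 h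
Reagents that add atoms: sodium chlorite, [Na+].[O-]Cl=O
Why: Pinnick oxidation converts the hindered aldehyde to the acid under mild buffered conditions, and the alkene scavenges HOCl so the electron-rich ring is not chlorinated; no stereocentre is formed.

**Step 10**
Reactants: 13
Product: 14 2,4-bis(methoxymethoxy)-6-methylbenzoyl chloride
Conditions: Ghosez reagent (1.2 equiv), CH2Cl2, 0 → 25 °C, 1 h; concentrate and use directly
Reagents that add atoms: 1-chloro-N,N,2-trimethylprop-1-en-1-amine, CC(C)=C(Cl)N(C)C (supplies Cl)
Why: Neutral acid-chloride formation avoids HCl-induced MOM cleavage; no stereocentre is formed.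

**Step 11**
Reactants: 10; 14
Product: 15 (7R)-3-[(E)-3-tert-butoxy-3-oxoprop-1-enyl]-7-methyl-6,8-dioxo-7,8-dihydro-6H-isochromen-7-yl 2,4-bis(methoxymethoxy)-6-methylbenzoate
Conditions: 14 (3 equiv), DMAP (1 equiv), Et3N (4 equiv), CH2Cl2, 0 → 25 °C, 16 h
Reagents that add atoms: none (acid chloride is reactant 14)
Why: DMAP-catalysed O-acylation of the acidic α,α′-dicarbonyl tertiary alcohol; C7 carries no hydrogen and cannot epimerise, so the R centre from Step 7 is retained.

**Step 12**
Reactants: 15
Product: 16 mitorubrinic acid
Conditions: TFA/CH2Cl2 1:2, anisole (10 equiv), 0 → 25 °C, 2 h; concentrate; RP-HPLC (water/MeCN with 0.1% HCO2H)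
Reagents that add atoms: none
Why: Acidolysis removes the tBu ester and both aryl MOM acetals in one step, with anisole trapping tBu⁺ and MeOCH2⁺; the quaternary C7 cannot epimerise under these conditions.

## Compound list
1 | methyl 2,2-dimethoxyacetate | COC(OC)C(=O)OC | starting material
2 | 2,2-dimethoxy-N-methoxy-N-methylacetamide | COC(OC)C(=O)N(C)OC | intermediate
3 | methyl 2,4-dihydroxy-3,6-dimethylbenzoate (atraric acid) | COC(=O)c1c(C)cc(O)c(C)c1O | starting material
4 | methyl 2,4-bis(methoxymethoxy)-3,6-dimethylbenzoate | COC(=O)c1c(C)cc(OCOC)c(C)c1OCOC | intermediate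
5 | methyl 2-(3,3-dimethoxy-2-oxopropyl)-4,6-bis(methoxymethoxy)-5-methylbenzoate | COC(=O)c1c(CC(=O)C(OC)OC)cc(OCOC)c(C)c1OCOC | intermediate
6 | 6,8-dihydroxy-7-methyl-1-oxo-1H-isochromene-3-carbaldehyde | O=CC1=Cc2cc(O)c(C)c(O)c2C(=O)O1 | intermediate
7 | tert-butyl (triphenylphosphoranylidene)acetate | CC(C)(C)OC(=O)C=P(c1ccccc1)(c1ccccc1)c1ccccc1 | starting material
8 | tert-butyl (E)-3-(6,8-dihydroxy-7-methyl-1-oxo-1H-isochromen-3-yl)acrylate | CC(C)(C)OC(=O)/C=C/C1=Cc2cc(O)c(C)c(O)c2C(=O)O1 | intermediate
9 | tert-butyl (E)-3-(1,6,8-trihydroxy-7-methyl-1H-isochromen-3-yl)acrylate (lactol; open form CC(C)(C)OC(=O)/C=C/C(=O)Cc1cc(O)c(C)c(O)c1C=O) | CC(C)(C)OC(=O)/C=C/C1=Cc2cc(O)c(C)c(O)c2C(O)O1 | intermediate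
10 | tert-butyl (E)-3-[(7R)-7-hydroxy-7-methyl-6,8-dioxo-7,8-dihydro-6H-isochromen-3-yl]acrylate | O[C@]1(C)C(=O)C=C2C=C(/C=C/C(=O)OC(C)(C)C)OC=C2C1=O | intermediate
11 | 2,4-dihydroxy-6-methylbenzaldehyde (orcinaldehyde) | Cc1cc(O)cc(O)c1C=O | starting material
12 | 2,4-bis(methoxymethoxy)-6-methylbenzaldehyde | Cc1cc(OCOC)cc(OCOC)c1C=O | intermediate
13 | 2,4-bis(methoxymethoxy)-6-methylbenzoic acid | Cc1cc(OCOC)cc(OCOC)c1C(=O)O | intermediate
14 | 2,4-bis(methoxymethoxy)-6-methylbenzoyl chloride | Cc1cc(OCOC)cc(OCOC)c1C(=O)Cl | intermediate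
15 | (7R)-7-acyloxy azaphilone, tBu ester, bis-MOM orsellinate (name as in Step 11) | Cc1cc(OCOC)cc(OCOC)c1C(=O)O[C@]1(C)C(=O)C=C2C=C(/C=C/C(=O)OC(C)(C)C)OC=C2C1=O | intermediate
16 | mitorubrinic acid | Cc1cc(O)cc(O)c1C(=O)O[C@]1(C)C(=O)C=C2C=C(/C=C/C(=O)O)OC=C2C1=O | target

## Totals
Total steps: 12. Longest linear sequence: 8 steps, from atraric acid (Steps 2, 3, 4, 5, 6, 7, 11, 12).

## Three steps most likely to fail
1. **Step 7 (monooxygenase).** The enzyme may reject the non-native tBu-acrylate chain, or the Michael-acceptor substrate may decompose in buffer.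
   Fallback: drop the enzyme and apply a chiral Cu(II)/(–)-sparteine/O2 hydroxylative dearomatisation (Porco-type) to the phenolic benzopyran derived from 9, accepting lower ee.
2. **Step 11 (acylation of the hindered, electron-poor tertiary alcohol with a 2,6-disubstituted aroyl chloride).** Conversion may be low.
   Fallback: transfer the orsellinoyl group enzymatically, using a pathway O-acyltransferase with orsellinoyl-SNAC on the free alcohol 10.
3. **Step 6 (DIBAL chemoselectivity).** Lactone reduction may be accompanied by over-reduction of the enoate, or the lactol may not be stable enough to use.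
   Fallback: reach 9 by the dihydroisocoumarin route: lateral lithiation of the TBS-protected atraric ester with acrolein, LiBH4 opening to the diol, selective primary TBS protection, cross-metathesis with tBu acrylate, DMP oxidation of the secondary alcohol, global desilylation, then MnO2 oxidation of the benzylic alcohol.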